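Qa goes to Qb by a plain first-order step, so the easy question comes first: when does Qb stop gaining?

    Qa → Qb (k1 = 0.045 s⁻¹)
    Qb → Qc (k2 = 0.0067 s⁻¹)
    Qc → Qd (k3 = 0.039 s⁻¹)
    Qa + Qd ⇌ Qe, settled at all times (K4 = 5.7 M⁻¹)

common to all: Qa 0.30 M
- theta: a single well-mixed tank run continuously and read at steady state, 4.50 min in it on average
- alpha: one stirred flow tank at steady state, fed with the mixture as stated, mean residence time 1.5 min
- gamma: everything together in a closed stirred flask, run for 1.5 min; time 1.5 min

- a species is counted by the Qa in it: one Qe counts as two
- amounts and yields of Qd count Qe too
- the stated concentrations are those of everything mixed, before any reaction; amounts are the same in each set-up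
- in an amount of Qd, one Qe counts as one Qd
- run time (gamma): 1.5 min

* order of the set-ups by the amount of Qb at the outlet or at the end, in percent of the Qa put in, highest first (theta / alpha / gamma)
* amount of Qb at the outlet or at the end, in percent of the Qa put in, theta
* amount of Qb at the outlet or at the end, in percent of the Qa put in, alpha
* amount of Qb at the outlet or at the end, in percent of the Qa put in, gamma

My quantity is the crossing time 0.829 min, the moment in a closed flask when step 1 makes Qb as fast as step 2 uses it, with Qe ignored: the logarithm of the ratio of the two rate constants, over their difference. The run time of gamma is longer, so by this reckoning Qb in gamma has begun to fall.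

Two of us dispute how much Qe matters. One points to the equilibrium constant times the starting Qa, 1.7, which is above one, and expects Qe to hold back much of the Qa. The other holds to the plain chain: Qb has a half-life of 1.7 min, longer than the 0.26 min of Qa, so Qa should shrink before much Qd stands to bind it.

My own reckoning is the bare chain, without Qe. It gives 62.2% in gamma, 32.9% in theta and 50.0% in alpha.

The forecast takes the chain's side but goes further, with step 4 included: gamma > alpha > theta, at 31%, 47.3% and 61.6%. For gamma it allows a small charge, since “Qe holds back Qa and delays its consumption by about 9 s”. So my gamma figure stands 0.60 percentage points above it.

The simulation gives gamma > alpha > theta, at 31.0%, 47.3% and 61.6%, and the forecast stands. The binding view has its ground in alpha, where the bare chain lies 2.7 points above the result, against 0.60 points in gamma.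

Gamma holds 70.8% Qb at 0.750 min, a reading earlier than the crossing time, and 61.6% at 1.50 min, a reading later than it. What would overturn the order is a later reading of the same flask. At 2.5 min, which is 3.02 crossing times, the bare chain gives 42.9%. That later reading of gamma holds 42.9% Qb, less than the 47.3% of alpha.

The rate constants come from no measurement; what happens was integrated by code.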